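A closed, stirred flask holds solid substrate that must dissolve before it can react.

solid substrate 0.050 M; time 5.0 min

    starting material → product, rate k1*[starting material]/(1 + ([starting material]/sat1)) (sat1 = 4.8 mM, k1 = 0.50 s⁻¹)
    solid substrate ⇌ starting material, rate k2*(cs2 - [starting material]) while solid is left; crystals form when [starting material] > cs2 (cs2 = 8.5 mM, k2 = 0.016 s⁻¹)

- solid, in amounts per volume of the solution: solid substrate
- at the start none of the solid substrate is in solution
- starting material means what is dissolved; the solid is not counted in it
- run time (flask): 5.0 min

- how much product there is at 5.0 min, in percent of the solid substrate charged
- concentration of starting material in solution at 5.0 min, in percent of saturation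

**Start rate.** Into empty solution the solid dissolves at 0.136 mM s⁻¹. Dissolution is the rate-limiting step, since its coefficient 0.016 s⁻¹ is far below the 0.50 s⁻¹ of the reaction.

**Two slowings.** Dissolved material pushes back on dissolution, which multiplies that rate by 0.969. This gives 0.132 mM s⁻¹, the throughput, the rate at which solid substrate passes through solution into product while solid lasts. Step 1 levels off near 2.40 mM s⁻¹, far above the throughput, so for the product you can drop that levelling-off. The start-up takes about 1.94 s, so the mean rate over the run is the throughput times 0.994.

**Accumulated effect.** The throughput over 5.0 min passes 39.6 mM, less than the 50 mM charged, so solid should remain to the end. With the mean rate, my yield is 78.6 %. The shortfall of the throughput from the start rate gives my percent of saturation, 3.10 %.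

**Forecast.** The forecast gives 78.4 % and 3.3 %, with “Dissolution is the slow step”, and its saturation is higher than mine.

**Result.** The flask gives 78.4 % of product and 3.27 % of saturation. The path to product has 50 % of its turnover behind it at 2.50 min. Over that time the throughput gives 39.6 %, and the flask holds 38.9 %. The neighbour flask with 0.030 M of solid substrate needs 3.79 min at the throughput, less than the 5.0 min it gets. In that neighbour, product reaches 100 % and 0 % of the charged solid substrate is left.

The numbers were chosen freely; the result is computed.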